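**Strategy.** The carbocycle (the six-membered ring of the 7-oxabicyclo[4.1.0]heptane core) is closed at the bond between the ring carbinol carbon and the neighbouring ring carbon that bears the 1-methylenealkyl side chain (C1–C6 of the cyclohexene intermediates). The array C1(OH)–C6H–C7(=CH2) is the retron of an intramolecular carbonyl-ene reaction. The precursor is an open-chain, fully oxygenated farnesane: a (3Z,6Z)-skipped trienal assembled from two α-silyloxy methyl ketones and a three-carbon bis-phosphonium linchpin. One operation makes the ring, the exocyclic methylene and two stereocentres under control of the C2 silyloxy centre. The carbinol is then inverted by oxidation and reduction; directed epoxidation, triple angeloylation and a Shi epoxidation complete the target.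

Key step: step 10

Remark: locants C1–C15 in the text are those of the farnesane chain of aldehyde 15 (C1 aldehyde carbon, C2 and C8 the silyloxy carbons, C3=C4 and C6=C7 the two Z alkenes, C14 the methyl on C7); in the ring compounds C1–C6 are the ring atoms in the same order.

Step 1
Reactants: 1 6-methylhept-5-en-2-one
Product: 2 (3S)-6-methyl-3-[(phenylamino)oxy]hept-5-en-2-one
Conditions: PhN=O (slow addition), D-proline (30 mol%), DMF, 0 °C (1 in threefold excess)
Reagents that add atoms: nitrosobenzene, O=Nc1ccccc1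
Why: Proline-catalysed α-aminoxylation (O-selective nitroso aldol) through the more substituted enamine oxygenates C3 and not the methyl group; D-proline is expected to give the (S) centre, the mirror image of the sense known for L-proline.

Step 2
Reactants: 2 (3S)-6-methyl-3-[(phenylamino)oxy]hept-5-en-2-one
Product: 3 (3S)-3-hydroxy-6-methylhept-5-en-2-one
Conditions: Zn, AcOH, THF, 0 °C → rt
Reagents that add atoms: none
Why: Reductive N–O cleavage; zinc in acetic acid breaks the weak N–O bond and should leave ketone, alkene and stereocentre untouched.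

Step 3
Reactants: 3 (3S)-3-hydroxy-6-methylhept-5-en-2-one
Product: 4 (3S)-3-{[tert-butyl(dimethyl)silyl]oxy}-6-methylhept-5-en-2-one
Conditions: TBSCl, imidazole, DMF, rt
Reagents that add atoms: tert-butylchlorodimethylsilane, CC(C)(C)[Si](C)(C)Cl
Why: Standard silylation; the ether provides the α-alkoxy group needed for the Z-selective Wittig reaction and lasts until the fluoride step.

Step 4
Reactants: 5 propane-1,3-diylbis(triphenylphosphonium) dibromide; 4 (3S)-3-{[tert-butyl(dimethyl)silyl]oxy}-6-methylhept-5-en-2-one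
Product: 7 [(3Z,5S)-5-{[tert-butyl(dimethyl)silyl]oxy}-4,8-dimethylnona-3,7-dien-1-yl]triphenylphosphonium bromide, via mono-ylide 6 (not isolated)
Conditions: 5 (2.5 equiv), KN(SiMe3)2 (1.1 equiv), THF, −78 → 0 °C; then 4, −78 °C → rt
Reagents that add atoms: none
Why: Wittig olefination of an α-alkoxy methyl ketone with a non-stabilised ylide places the oxygen-bearing carbon cis to the ylide chain (Still's Z-selective variant), which sets the 6Z alkene; excess bis-salt with about one equivalent of base keeps the second phosphonium group intact.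

Step 5
Reactants: 8 methyl (4S)-2,2-dimethyl-1,3-dioxolane-4-carboxylate
Product: 10 1-[(4S)-2,2-dimethyl-1,3-dioxolan-4-yl]ethan-1-one, via Weinreb amide 9 (not isolated)
Conditions: MeNH(OMe)·HCl, i-PrMgCl, THF, −20 °C; then MeMgBr, 0 °C; aq. NH4Cl
Reagents that add atoms: methylmagnesium bromide, C[Mg]Br
Why: One-pot Weinreb amide formation and Grignard addition; the chelated tetrahedral intermediate stops the addition at the methyl ketone and the α-stereocentre should be preserved.

Step 6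
Reactants: 7 [(3Z,5S)-5-{[tert-butyl(dimethyl)silyl]oxy}-4,8-dimethylnona-3,7-dien-1-yl]triphenylphosphonium bromide; 10 1-[(4S)-2,2-dimethyl-1,3-dioxolan-4-yl]ethan-1-one
Product: 12 tert-butyl({(5S,6Z,9Z)-10-[(4R)-2,2-dimethyl-1,3-dioxolan-4-yl]-2,6-dimethylundeca-2,6,9-trien-5-yl}oxy)dimethylsilane, via ylide 11 (not isolated)
Conditions: KN(SiMe3)2 (1.05 equiv), THF, −78 °C; then 10, −78 °C → rt
Reagents that add atoms: none
Why: A second Still-type Z-selective Wittig reaction of a non-stabilised ylide with an α-alkoxy ketone sets the 3Z alkene, in which C2 and C5 are cis as the ring closure demands, and completes the C15 chain.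

Step 7
Reactants: 12 tert-butyl({(5S,6Z,9Z)-10-[(4R)-2,2-dimethyl-1,3-dioxolan-4-yl]-2,6-dimethylundeca-2,6,9-trien-5-yl}oxy)dimethylsilane
Product: 13 (2R,3Z,6Z,8S)-8-{[tert-butyl(dimethyl)silyl]oxy}-3,7,11-trimethyldodeca-3,6,10-triene-1,2-diol
Conditions: CuCl2·2H2O, MeCN, 0 °C → rt
Reagents that add atoms: none
Why: Mild acetal hydrolysis; hydrated CuCl2 in acetonitrile cleaves terminal acetonides and should leave the secondary TBS ether and the skipped triene intact.

Step 8
Reactants: 13 (2R,3Z,6Z,8S)-8-{[tert-butyl(dimethyl)silyl]oxy}-3,7,11-trimethyldodeca-3,6,10-triene-1,2-diol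
Product: 14 (2R,3Z,6Z,8S)-8-{[tert-butyl(dimethyl)silyl]oxy}-3,7,11-trimethyl-1,2-bis[(triethylsilyl)oxy]dodeca-3,6,10-triene
Conditions: TESCl, imidazole, DMAP (cat.), CH2Cl2, 0 °C → rt
Reagents that add atoms: chlorotriethylsilane, CC[Si](Cl)(CC)CC
Why: Silylation of both hydroxyls prepares the selective oxidation of the primary position and puts a bulky, non-chelating group on O2.

Step 9
Reactants: 14 (2R,3Z,6Z,8S)-8-{[tert-butyl(dimethyl)silyl]oxy}-3,7,11-trimethyl-1,2-bis[(triethylsilyl)oxy]dodeca-3,6,10-triene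
Product: 15 (2R,3Z,6Z,8S)-8-{[tert-butyl(dimethyl)silyl]oxy}-3,7,11-trimethyl-2-[(triethylsilyl)oxy]dodeca-3,6,10-trienal
Conditions: (COCl)2, DMSO, CH2Cl2, −78 → −30 °C; then Et3N, −78 → 0 °C; used at once
Reagents that add atoms: none
Why: Swern oxidation of a silyl ether; the primary triethylsilyl ether is cleaved and oxidised in the same flask while the secondary silyl ethers persist, so the sensitive α-silyloxy aldehyde is unveiled without a free diol stage.

Step 10
Reactants: 15 (2R,3Z,6Z,8S)-8-{[tert-butyl(dimethyl)silyl]oxy}-3,7,11-trimethyl-2-[(triethylsilyl)oxy]dodeca-3,6,10-trienal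
Product: 16 (1R,2R,6R)-6-[(3S)-3-{[tert-butyl(dimethyl)silyl]oxy}-6-methylhepta-1,5-dien-2-yl]-3-methyl-2-[(triethylsilyl)oxy]cyclohex-3-en-1-ol
Conditions: MeAl(OC6H2-4-Br-2,6-t-Bu2)2 (MABR, 2 equiv), CH2Cl2, −78 → −40 °C; aq. NaHCO3
Reagents that add atoms: none
Why: Lewis-acid-promoted intramolecular carbonyl-ene reaction, the closest known case being the citronellal-to-isopulegol cyclisation: the aluminium-activated aldehyde carbon C1 bonds to C6 while the carbonyl oxygen accepts a hydrogen from the C14 methyl group in one six-centre transition state, so that ring, C1 carbinol and C7=C14 methylene arise together. The ring closes in the 6-exo mode with respect to both the C=O and the C6=C7 π bond, through a chair-like half-chair that already contains the cis C3=C4 double bond. C1 is controlled by the alkene geometry: the methyl group is trans to the tether (6Z), and only the chair with the carbonyl oxygen equatorial can reach its hydrogens, which puts C1–OH trans to the equatorial C6 side chain (the isopulegol relationship). C6 is controlled by the C2 stereocentre: the monodentate, very hindered aluminium aryloxide cannot chelate, and the half-chair with the C2 silyloxy group pseudo-equatorial, antiperiplanar to the forming C1–C6 bond (polar Felkin–Anh) and not syn to the complexed carbonyl, should be favoured, which sets C6 cis to O2. The step needs hydrogen abstraction from C14 and not from C8–H (C8 is cis to the tether, out of reach of an equatorial oxygen, and is deactivated inductively by its silyloxy group) and reaction at C6=C7 and not at the distant C10=C11 alkene (secured by ring size). The C1 configuration that results is inverted in steps 11 and 12.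

Step 11
Reactants: 16 (1R,2R,6R)-6-[(3S)-3-{[tert-butyl(dimethyl)silyl]oxy}-6-methylhepta-1,5-dien-2-yl]-3-methyl-2-[(triethylsilyl)oxy]cyclohex-3-en-1-ol
Product: 17 (2R,6R)-6-[(3S)-3-{[tert-butyl(dimethyl)silyl]oxy}-6-methylhepta-1,5-dien-2-yl]-3-methyl-2-[(triethylsilyl)oxy]cyclohex-3-en-1-one
Conditions: Dess–Martin periodinane, NaHCO3, CH2Cl2, 0 °C → rt
Reagents that add atoms: none
Why: Dess–Martin oxidation under buffered, amine-free conditions should give the β,γ-unsaturated α-silyloxy ketone without epimerisation at C2 or C6 and without conjugation.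

Step 12
Reactants: 17 (2R,6R)-6-[(3S)-3-{[tert-butyl(dimethyl)silyl]oxy}-6-methylhepta-1,5-dien-2-yl]-3-methyl-2-[(triethylsilyl)oxy]cyclohex-3-en-1-one
Product: 18 (1S,2R,6R)-6-[(3S)-3-{[tert-butyl(dimethyl)silyl]oxy}-6-methylhepta-1,5-dien-2-yl]-3-methyl-2-[(triethylsilyl)oxy]cyclohex-3-en-1-ol
Conditions: LiBH(s-Bu)3 (L-Selectride), THF, −78 °C; H2O
Reagents that add atoms: none
Why: L-Selectride reduction; the bulky borohydride attacks the ketone flanked by two equatorial substituents from the equatorial side and should give the axial alcohol cis to both neighbours, as in the reduction of isopulegone to neoisopulegol.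

Step 13
Reactants: 18 (1S,2R,6R)-6-[(3S)-3-{[tert-butyl(dimethyl)silyl]oxy}-6-methylhepta-1,5-dien-2-yl]-3-methyl-2-[(triethylsilyl)oxy]cyclohex-3-en-1-ol
Product: 19 (1R,2S,3S,4R,6R)-4-[(3S)-3-{[tert-butyl(dimethyl)silyl]oxy}-6-methylhepta-1,5-dien-2-yl]-1-methyl-2-[(triethylsilyl)oxy]-7-oxabicyclo[4.1.0]heptan-3-ol
Conditions: VO(acac)2 (5 mol%), t-BuOOH (decane), CH2Cl2, 0 °C → rt
Reagents that add atoms: tert-butyl hydroperoxide, CC(C)(C)OO
Why: Vanadium-catalysed hydroxyl-directed epoxidation; the axial homoallylic C1 hydroxyl delivers oxygen to the trisubstituted ring alkene on its own face, cis to O1 and O2, while the undirected prenyl alkene and the less nucleophilic 1,1-disubstituted alkene should stay intact.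

Step 14
Reactants: 19 (1R,2S,3S,4R,6R)-4-[(3S)-3-{[tert-butyl(dimethyl)silyl]oxy}-6-methylhepta-1,5-dien-2-yl]-1-methyl-2-[(triethylsilyl)oxy]-7-oxabicyclo[4.1.0]heptan-3-ol
Product: 20 (1S,2S,3S,4R,6R)-4-[(3S)-3-hydroxy-6-methylhepta-1,5-dien-2-yl]-1-methyl-7-oxabicyclo[4.1.0]heptane-2,3-diol
Conditions: n-Bu4NF, AcOH, THF, 0 °C → rt
Reagents that add atoms: none
Why: Fluoride-mediated desilylation removes both silyl ethers; the cis epoxy alcohol cannot undergo Payne rearrangement because its alkoxide cannot reach the backside of the epoxide.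

Step 15
Reactants: 20 (1S,2S,3S,4R,6R)-4-[(3S)-3-hydroxy-6-methylhepta-1,5-dien-2-yl]-1-methyl-7-oxabicyclo[4.1.0]heptane-2,3-diol
Product: 21 (1R,2S,3S,4R,6R)-1-methyl-4-{(3S)-6-methyl-3-[(2Z)-2-methylbut-2-enoyloxy]hepta-1,5-dien-2-yl}-7-oxabicyclo[4.1.0]heptane-2,3-diyl bis[(2Z)-2-methylbut-2-enoate]
Conditions: angelic acid (6 equiv), 2,4,6-trichlorobenzoyl chloride (6 equiv), Et3N, toluene, rt, filter; then 20, toluene, 80 °C
Reagents that add atoms: angelic acid [(2Z)-2-methylbut-2-enoic acid], C/C=C(/C)C(O)=O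
Why: Yamaguchi esterification with the preformed mixed anhydride and without a nucleophilic catalyst should acylate hindered secondary alcohols with angelic acid without Z-to-E isomerisation.

Step 16
Reactants: 21 (1R,2S,3S,4R,6R)-1-methyl-4-{(3S)-6-methyl-3-[(2Z)-2-methylbut-2-enoyloxy]hepta-1,5-dien-2-yl}-7-oxabicyclo[4.1.0]heptane-2,3-diyl bis[(2Z)-2-methylbut-2-enoate]
Product: 22 (1R,2S,3S,4R,6R)-4-{(3S)-4-[(2R)-3,3-dimethyloxiran-2-yl]-3-[(2Z)-2-methylbut-2-enoyloxy]but-1-en-2-yl}-1-methyl-7-oxabicyclo[4.1.0]heptane-2,3-diyl bis[(2Z)-2-methylbut-2-enoate] (CNP0258231.4)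
Conditions: Shi ketone (D-fructose-derived, 30 mol%), Oxone (2KHSO5·KHSO4·K2SO4), K2CO3, n-Bu4NHSO4, MeCN/CH2(OMe)2/aq. Na2B4O7 buffer, 0 °C
Reagents that add atoms: potassium peroxymonosulfate (active component of Oxone), [K+].[O-]S(=O)(=O)OO
Why: Shi asymmetric epoxidation; the chiral dioxirane should attack only the electron-rich trisubstituted prenyl alkene, and its spiro transition state delivers oxygen to the face that gives the (R) epoxide, while the angelate and 1,1-disubstituted alkenes are too electron-poor or hindered to compete.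

**Compound list**

1 | 6-methylhept-5-en-2-one | CC(=O)CCC=C(C)C | starting material
2 | (3S)-6-methyl-3-[(phenylamino)oxy]hept-5-en-2-one | CC(=O)[C@H](CC=C(C)C)ONc1ccccc1 | intermediate
3 | (3S)-3-hydroxy-6-methylhept-5-en-2-one | CC(=O)[C@H](CC=C(C)C)O | intermediate
4 | (3S)-3-{[tert-butyl(dimethyl)silyl]oxy}-6-methylhept-5-en-2-one | CC(=O)[C@H](CC=C(C)C)O[Si](C)(C)C(C)(C)C | intermediate
5 | propane-1,3-diylbis(triphenylphosphonium) dibromide | [Br-].[Br-].c1ccc(cc1)[P+](c1ccccc1)(c1ccccc1)CCC[P+](c1ccccc1)(c1ccccc1)c1ccccc1 | starting material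
6 | triphenyl[3-(triphenyl-λ5-phosphanylidene)propyl]phosphonium bromide (mono-ylide, not isolated) | [Br-].c1ccc(cc1)[P+](c1ccccc1)(c1ccccc1)CCC=P(c1ccccc1)(c1ccccc1)c1ccccc1 | intermediate
7 | [(3Z,5S)-5-{[tert-butyl(dimethyl)silyl]oxy}-4,8-dimethylnona-3,7-dien-1-yl]triphenylphosphonium bromide | [Br-].c1ccc(cc1)[P+](c1ccccc1)(c1ccccc1)CC/C=C(/C)[C@H](CC=C(C)C)O[Si](C)(C)C(C)(C)C | intermediate
8 | methyl (4S)-2,2-dimethyl-1,3-dioxolane-4-carboxylate | COC(=O)[C@@H]1COC(C)(C)O1 | starting material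
9 | (4S)-N-methoxy-N,2,2-trimethyl-1,3-dioxolane-4-carboxamide (Weinreb amide, not isolated) | CON(C)C(=O)[C@@H]1COC(C)(C)O1 | intermediate
10 | 1-[(4S)-2,2-dimethyl-1,3-dioxolan-4-yl]ethan-1-one | CC(=O)[C@@H]1COC(C)(C)O1 | intermediate
11 | tert-butyl{[(5S,6Z)-2,6-dimethyl-9-(triphenyl-λ5-phosphanylidene)nona-2,6-dien-5-yl]oxy}dimethylsilane (ylide, not isolated) | C(=P(c1ccccc1)(c1ccccc1)c1ccccc1)C/C=C(/C)[C@H](CC=C(C)C)O[Si](C)(C)C(C)(C)C | intermediate
12 | tert-butyl({(5S,6Z,9Z)-10-[(4R)-2,2-dimethyl-1,3-dioxolan-4-yl]-2,6-dimethylundeca-2,6,9-trien-5-yl}oxy)dimethylsilane | CC1(C)OC[C@H](O1)/C(C)=C\C/C=C(/C)[C@H](CC=C(C)C)O[Si](C)(C)C(C)(C)C | intermediate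
13 | (2R,3Z,6Z,8S)-8-{[tert-butyl(dimethyl)silyl]oxy}-3,7,11-trimethyldodeca-3,6,10-triene-1,2-diol | OC[C@H](O)/C(C)=C\C/C=C(/C)[C@H](CC=C(C)C)O[Si](C)(C)C(C)(C)C | intermediate
14 | (2R,3Z,6Z,8S)-8-{[tert-butyl(dimethyl)silyl]oxy}-3,7,11-trimethyl-1,2-bis[(triethylsilyl)oxy]dodeca-3,6,10-triene | CC[Si](CC)(CC)OC[C@H](O[Si](CC)(CC)CC)/C(C)=C\C/C=C(/C)[C@H](CC=C(C)C)O[Si](C)(C)C(C)(C)C | intermediate
15 | (2R,3Z,6Z,8S)-8-{[tert-butyl(dimethyl)silyl]oxy}-3,7,11-trimethyl-2-[(triethylsilyl)oxy]dodeca-3,6,10-trienal | O=C[C@H](O[Si](CC)(CC)CC)/C(C)=C\C/C=C(/C)[C@H](CC=C(C)C)O[Si](C)(C)C(C)(C)C | intermediate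
16 | (1R,2R,6R)-6-[(3S)-3-{[tert-butyl(dimethyl)silyl]oxy}-6-methylhepta-1,5-dien-2-yl]-3-methyl-2-[(triethylsilyl)oxy]cyclohex-3-en-1-ol (C1–OH trans to O2 and to the side chain) | C=C([C@H](CC=C(C)C)O[Si](C)(C)C(C)(C)C)[C@H]1CC=C(C)[C@@H](O[Si](CC)(CC)CC)[C@@H]1O | intermediate
17 | (2R,6R)-6-[(3S)-3-{[tert-butyl(dimethyl)silyl]oxy}-6-methylhepta-1,5-dien-2-yl]-3-methyl-2-[(triethylsilyl)oxy]cyclohex-3-en-1-one | C=C([C@H](CC=C(C)C)O[Si](C)(C)C(C)(C)C)[C@H]1CC=C(C)[C@@H](O[Si](CC)(CC)CC)C1=O | intermediate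
18 | (1S,2R,6R)-6-[(3S)-3-{[tert-butyl(dimethyl)silyl]oxy}-6-methylhepta-1,5-dien-2-yl]-3-methyl-2-[(triethylsilyl)oxy]cyclohex-3-en-1-ol (all-cis) | C=C([C@H](CC=C(C)C)O[Si](C)(C)C(C)(C)C)[C@H]1CC=C(C)[C@@H](O[Si](CC)(CC)CC)[C@H]1O | intermediate
19 | (1R,2S,3S,4R,6R)-4-[(3S)-3-{[tert-butyl(dimethyl)silyl]oxy}-6-methylhepta-1,5-dien-2-yl]-1-methyl-2-[(triethylsilyl)oxy]-7-oxabicyclo[4.1.0]heptan-3-ol | C=C([C@H](CC=C(C)C)O[Si](C)(C)C(C)(C)C)[C@H]1C[C@H]2O[C@@]2(C)[C@@H](O[Si](CC)(CC)CC)[C@H]1O | intermediate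
20 | (1S,2S,3S,4R,6R)-4-[(3S)-3-hydroxy-6-methylhepta-1,5-dien-2-yl]-1-methyl-7-oxabicyclo[4.1.0]heptane-2,3-diol | C=C([C@H](CC=C(C)C)O)[C@H]1C[C@H]2O[C@@]2(C)[C@@H](O)[C@H]1O | intermediate
21 | (1R,2S,3S,4R,6R)-1-methyl-4-{(3S)-6-methyl-3-[(2Z)-2-methylbut-2-enoyloxy]hepta-1,5-dien-2-yl}-7-oxabicyclo[4.1.0]heptane-2,3-diyl bis[(2Z)-2-methylbut-2-enoate] | C=C([C@H](CC=C(C)C)OC(=O)/C(C)=C\C)[C@H]1C[C@H]2O[C@@]2(C)[C@@H](OC(=O)/C(C)=C\C)[C@H]1OC(=O)/C(C)=C\C | intermediate
22 | (1R,2S,3S,4R,6R)-4-{(3S)-4-[(2R)-3,3-dimethyloxiran-2-yl]-3-[(2Z)-2-methylbut-2-enoyloxy]but-1-en-2-yl}-1-methyl-7-oxabicyclo[4.1.0]heptane-2,3-diyl bis[(2Z)-2-methylbut-2-enoate] | C=C([C@H](C[C@H]1OC1(C)C)OC(=O)/C(C)=C\C)[C@H]1C[C@H]2O[C@@]2(C)[C@@H](OC(=O)/C(C)=C\C)[C@H]1OC(=O)/C(C)=C\C | target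

**Total step count:** 16. **Longest linear sequence:** 15 (steps 1–4 and 6–16; step 5 is a side branch).

**Steps most likely to fail**

Step 10 (key step). The two half-chairs that differ in the placement of the C2 silyloxy group (pseudo-equatorial versus pseudo-axial) may not be well discriminated, or hydrogen transfer may lag behind C–C bond formation, so that facial selectivity at C6 relative to C2 is lost. The fallback takes the C2 stereocentre out of the ring-closing event and lets a chiral catalyst decide. It sets out from diol 13. Double Swern oxidation should give the 2-oxoaldehyde (3Z,6Z,8S)-8-{[tert-butyl(dimethyl)silyl]oxy}-3,7,11-trimethyl-2-oxododeca-3,6,10-trienal F1. Cu(OTf)2 with the tert-butyl-bis(oxazoline) enantiomer that gives the (5R,6R) product binds the 1,2-dicarbonyl unit and catalyses the ene closure (a reaction type known for glyoxylates, pyruvates and unsaturated α-keto esters), again through the all-equatorial chair. This should give the trans α-hydroxy enone (5R,6R)-5-[(3S)-3-{[tert-butyl(dimethyl)silyl]oxy}-6-methylhepta-1,5-dien-2-yl]-6-hydroxy-2-methylcyclohex-2-en-1-one F2. A Mitsunobu reaction with angelic acid (PPh3, DIAD) inverts the carbinol and installs the first ester, giving the cis keto angelate (1S,6R)-6-[(3S)-3-{[tert-butyl(dimethyl)silyl]oxy}-6-methylhepta-1,5-dien-2-yl]-3-methyl-2-oxocyclohex-3-en-1-yl (2Z)-2-methylbut-2-enoate F3. NaBH4/CeCl3·7H2O should reduce the enone from the axial direction to the all-cis allylic alcohol (1S,2R,6R)-6-[(3S)-3-{[tert-butyl(dimethyl)silyl]oxy}-6-methylhepta-1,5-dien-2-yl]-2-hydroxy-3-methylcyclohex-3-en-1-yl (2Z)-2-methylbut-2-enoate F4. VO(acac)2/t-BuOOH, now directed by the allylic hydroxyl, gives the cis epoxy alcohol mono-angelate F5, and n-Bu4NF/AcOH gives the epoxy diol mono-angelate F6. The conditions of step 15 then acylate the two free hydroxyls, and the fallback comes back to the route at 21.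

Step 15. Acylation of the hindered C1 and C2 hydroxyls may stay incomplete, and forcing conditions may isomerise the angelate to the tiglate. The fallback builds the Z alkene after acylation. It sets out from triol 20. DCC/DMAP esterification with 2-[bis(2,2,2-trifluoroethoxy)phosphoryl]propanoic acid should give the tris(phosphonopropanoate) of 20 F7. A threefold Still–Gennari olefination (KN(SiMe3)2, 18-crown-6, THF, −78 °C, then acetaldehyde) should form the three Z-configured 2-methylbut-2-enoates, and the fallback comes back to the route at 21.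

Step 4. Statistical double olefination of the bis-salt and proton exchange between the ylide and the product salt may erode the mono-Wittig reaction. The fallback uses a differentiated three-carbon linchpin and sets out from ketone 4. The ylide of (3-hydroxypropyl)triphenylphosphonium bromide (2 equiv KN(SiMe3)2, THF, −78 °C → rt) should give the homoallylic alcohol (3Z,5S)-5-{[tert-butyl(dimethyl)silyl]oxy}-4,8-dimethylnona-3,7-dien-1-ol F8. I2/PPh3/imidazole gives tert-butyl{[(5S,6Z)-9-iodo-2,6-dimethylnona-2,6-dien-5-yl]oxy}dimethylsilane F9, and PPh3 in MeCN at reflux gives [(3Z,5S)-5-{[tert-butyl(dimethyl)silyl]oxy}-4,8-dimethylnona-3,7-dien-1-yl]triphenylphosphonium iodide F10. This salt is used in step 6 in place of 7, and the fallback comes back to the route at 12.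

**Further compounds**

F1 | step 10 | (3Z,6Z,8S)-8-{[tert-butyl(dimethyl)silyl]oxy}-3,7,11-trimethyl-2-oxododeca-3,6,10-trienal | O=CC(=O)/C(C)=C\C/C=C(/C)[C@H](CC=C(C)C)O[Si](C)(C)C(C)(C)C
F2 | step 10 | (5R,6R)-5-[(3S)-3-{[tert-butyl(dimethyl)silyl]oxy}-6-methylhepta-1,5-dien-2-yl]-6-hydroxy-2-methylcyclohex-2-en-1-one | C=C([C@H](CC=C(C)C)O[Si](C)(C)C(C)(C)C)[C@H]1CC=C(C)C(=O)[C@@H]1O
F3 | step 10 | (1S,6R)-6-[(3S)-3-{[tert-butyl(dimethyl)silyl]oxy}-6-methylhepta-1,5-dien-2-yl]-3-methyl-2-oxocyclohex-3-en-1-yl (2Z)-2-methylbut-2-enoate | C=C([C@H](CC=C(C)C)O[Si](C)(C)C(C)(C)C)[C@H]1CC=C(C)C(=O)[C@H]1OC(=O)/C(C)=C\C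
F4 | step 10 | (1S,2R,6R)-6-[(3S)-3-{[tert-butyl(dimethyl)silyl]oxy}-6-methylhepta-1,5-dien-2-yl]-2-hydroxy-3-methylcyclohex-3-en-1-yl (2Z)-2-methylbut-2-enoate | C=C([C@H](CC=C(C)C)O[Si](C)(C)C(C)(C)C)[C@H]1CC=C(C)[C@@H](O)[C@H]1OC(=O)/C(C)=C\C
F5 | step 10 | cis epoxy alcohol mono-angelate, C8 TBS ether (1,2-epoxide, C2–OH and C1 angelate all cis to the side chain) | C=C([C@H](CC=C(C)C)O[Si](C)(C)C(C)(C)C)[C@H]1C[C@H]2O[C@@]2(C)[C@@H](O)[C@H]1OC(=O)/C(C)=C\C
F6 | step 10 | epoxy diol mono-angelate (F5 without the silyl group) | C=C([C@H](CC=C(C)C)O)[C@H]1C[C@H]2O[C@@]2(C)[C@@H](O)[C@H]1OC(=O)/C(C)=C\C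
F7 | step 15 | tris{2-[bis(2,2,2-trifluoroethoxy)phosphoryl]propanoate} of 20 | C=C([C@H](CC=C(C)C)OC(=O)C(C)P(=O)(OCC(F)(F)F)OCC(F)(F)F)[C@H]1C[C@H]2O[C@@]2(C)[C@@H](OC(=O)C(C)P(=O)(OCC(F)(F)F)OCC(F)(F)F)[C@H]1OC(=O)C(C)P(=O)(OCC(F)(F)F)OCC(F)(F)F
F8 | step 4 | (3Z,5S)-5-{[tert-butyl(dimethyl)silyl]oxy}-4,8-dimethylnona-3,7-dien-1-ol | OCC/C=C(/C)[C@H](CC=C(C)C)O[Si](C)(C)C(C)(C)C
F9 | step 4 | tert-butyl{[(5S,6Z)-9-iodo-2,6-dimethylnona-2,6-dien-5-yl]oxy}dimethylsilane | ICC/C=C(/C)[C@H](CC=C(C)C)O[Si](C)(C)C(C)(C)C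
F10 | step 4 | [(3Z,5S)-5-{[tert-butyl(dimethyl)silyl]oxy}-4,8-dimethylnona-3,7-dien-1-yl]triphenylphosphonium iodide | [I-].c1ccc(cc1)[P+](c1ccccc1)(c1ccccc1)CC/C=C(/C)[C@H](CC=C(C)C)O[Si](C)(C)C(C)(C)C
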